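Readings and results are calculated from invented constants, and the scatter is random.

Count turnovers first: divide the target by the catalyst charged.

common to all: substrate 0.10 M
- Thursday's: free catalyst 0.28 mol%; run made earlier
- Friday's: free catalyst 0.44 mol%; run made earlier
- flask: free catalyst 0.2 mol%

- Thursday's (time / min: target / %): 2.00: 23; 3.00: 30; 4.00: 29; 6.00: 34; 10.0: 41; 15.0: 47; 25.0: 61
- Friday's (time / min: target / %): 3.00: 37; 6.00: 47; 10.0: 54; 15.0: 64; 20.0: 68; 25.0: 73

(scatter of a reading: 1.5 percentage points)

Thursday's run reads 82.1 at 2.00 min, the turnovers per catalyst charged, and Friday's run reads 84.1 at 3.00 min, at a different loading. Thursday's run turns over at 41.0 /min per catalyst charged up to 2.00 min, then at 8.04 /min from there up to 10.0 min, which is slower, so I call the early part a burst.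

The flask reaches 10% conversion at 50.0 turnovers per catalyst charged, fewer than the 82.1 of Thursday's run, so I place that point inside the burst. With its catalyst charged twice over, the flask needs 25.0 turnovers per catalyst charged, earlier in the burst, so I expect an order above 1.

- apparent order in free catalyst when 10% of the substrate are converted (percent change of the rate of making target for one percent more free catalyst charged)
- factor on the rate of making target when 10% of the substrate are converted if free catalyst is charged twice over

The forecast gives an order of 2 and a factor of 3, holding that “more catalyst has more burst remaining at fixed conversion”. The flask gives 1.6 and 2.60, both lower than the forecast.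

    substrate + free catalyst → catalyst intermediate (k = 29.0 /M/s)
    free catalyst ⇌ dormant form (K = 16.0, k = 0.0215 /s)
    catalyst intermediate ⇌ free catalyst + target (K = 0.0150 M, k = 59.8 /s)

Free catalyst takes up substrate at 170 /min with substrate as charged and turns into the dormant form, which is off-cycle, at 1.3 /min, a ratio of 135. At 2.00 min the flask holds 70.6% of its catalyst as dormant form and 19.0% target, which is 95.1 turnovers per catalyst charged, against the 82.1 read on Thursday's run.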